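**Strategy.** The route rests on cutting the C7–aryl and C8–carboxyl bonds of the bicyclo[2.2.2]oct-5-ene-2,3-dione core (bridgeheads C1, C4). A vicinal aryl/carboxyl pair on one two-carbon bridge is the imprint of aryl–palladium and CO adding across an alkene. One enantioselective aryl-methoxycarbonylation of the C2v-symmetric 2,2,3,3-tetramethoxybicyclo[2.2.2]octa-5,7-diene therefore sets C1, C4, C7 and C8 together. The precursor carries acyclic methyl ketals, released by the final mild acid, and is made from veratrole by anodic ketalisation and Diels–Alder reaction. The cis carboxyl then directs C5–H olefination before C8 is inverted, and the base-sensitive danshensu ester is attached last.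

Key step: step 5

Remarks and assumptions:
- Core numbering used throughout: bridgeheads C1 and C4; C2 (on C1) and C3 (on C4) are the dione/ketal carbons; C5=C6 is the alkene with C5 on C4; C7 (aryl) is on C1 and C8 (carboxyl) is on C4.
- Ar = 2,2-dimethyl-1,3-benzodioxol-5-yl; PMB = 4-methoxybenzyl.
- Assumption: (R)-BINAP is taken to select the alkene carbon that leads to the enantiomer drawn; if induction runs the other way, (S)-BINAP is used with no other change.
- The dione is carried as two dimethyl ketals because a bis-dioxolane of an α-diketone would need hydrolysis conditions that also cleave the dienoate–lactate ester.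
- The lactate unit is attached only after the last alkoxide step, since an α-acyloxy ester would racemise and transesterify there.

Step 1
Reactants: 1 veratrole (1,2-dimethoxybenzene)
Product: 2 5,5,6,6-tetramethoxycyclohexa-1,3-diene
Conditions: Pt anode and cathode, undivided cell, constant current, 1% KOH in MeOH, 0 °C
Reagents that add atoms: methanol, CO
Why: Anodic methoxylation (two-electron oxidation of the electron-rich arene with methanol capture at both oxygen-bearing carbons) should give the o-quinone bis(dimethyl ketal), which has no stereocentre.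

Step 2
Reactants: 2 5,5,6,6-tetramethoxycyclohexa-1,3-diene; 3 (E)-1,2-bis(phenylsulfonyl)ethene
Product: 4 racemic trans-2,2,3,3-tetramethoxy-7,8-bis(phenylsulfonyl)bicyclo[2.2.2]oct-5-ene
Conditions: toluene, 100 °C
Reagents that add atoms: none
Why: Diels–Alder reaction of a cyclohexa-1,3-diene with a doubly sulfonyl-activated acetylene equivalent; the (E)-dienophile can give only the trans disulfone, a racemate whose stereocentres are erased in step 3.

Step 3
Reactants: 4 racemic trans-2,2,3,3-tetramethoxy-7,8-bis(phenylsulfonyl)bicyclo[2.2.2]oct-5-ene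
Product: 5 2,2,3,3-tetramethoxybicyclo[2.2.2]octa-5,7-diene (achiral, C2v)
Conditions: 5% Na/Hg, NaH2PO4, MeOH/THF, −20 °C; product handled below 60 °C
Reagents that add atoms: none
Why: Julia-type reductive elimination of the vicinal bis-sulfone should unveil the second alkene without touching the ketals, and the low temperature guards against retro-Diels–Alder loss of tetramethoxyethene.

Step 4
Reactants: 6 2,2-dimethyl-1,3-benzodioxole
Product: 7 5-iodo-2,2-dimethyl-1,3-benzodioxole
Conditions: NIS, TFA (10 mol %), MeCN, rt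
Reagents that add atoms: N-iodosuccinimide, O=C1CCC(=O)N1I
Why: Electrophilic aromatic iodination; the two positions para to a ring oxygen are equivalent, so only the 5-iodide should form.

Step 5
Reactants: 5 2,2,3,3-tetramethoxybicyclo[2.2.2]octa-5,7-diene (1.5 equiv); 7 5-iodo-2,2-dimethyl-1,3-benzodioxole; 8 carbon monoxide
Product: 9 methyl 7-Ar-2,2,3,3-tetramethoxybicyclo[2.2.2]oct-5-ene-8-carboxylate, C7 aryl and C8 ester cis and both syn to the C5=C6 bridge, single enantiomer as in the SMILES
Conditions: Pd(OAc)2 (5 mol %), (R)-BINAP (7.5 mol %), Ag2CO3 (0.6 equiv), CO (1 atm, balloon), MeOH/toluene 1:4, 50 °C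
Reagents that add atoms: methanol, CO
Why: Proposed new method: oxidative addition of 7 to zerovalent palladium and iodide abstraction by silver should give a cationic aryl–palladium–BINAP species that binds one alkene of 5 on the face turned toward the second alkene (the four methoxy groups block the ketal-flanked face) and inserts syn to form C7–aryl; the alkyl–palladium at C8 has its only syn β-hydrogen at bridgehead C4, so it cannot eliminate, inserts CO with retention and is cleaved by methanol to 9 with return of zerovalent palladium. The closest known reaction type is the cis,exo aryl-alkoxycarbonylation of norbornene and norbornadiene with aryl halides, CO and alcohols, together with BINAP-controlled enantioselective hydroarylation of norbornenes; a bicyclo[2.2.2]octadiene has not been used in either. No ring is closed. C7 and C8 are set cis by syn insertion and retentive CO insertion, their position syn to the C5=C6 bridge follows from attack anti to the ketal bridge, and C1 and C4 become stereogenic in the same event, their sense fixed by which of the four symmetry-related alkene carbons takes the aryl group. That choice between two mutually enantiotopic pairs of homotopic carbons is the one selectivity the substrate cannot supply and must come from the bisphosphine held on the cationic metal. CO insertion into the aryl–palladium bond before alkene insertion is countered by the low CO pressure and the excess of 5, and the hindered remaining alkene of 9 should not react again.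

Step 6
Reactants: 9 methyl 7-Ar-2,2,3,3-tetramethoxybicyclo[2.2.2]oct-5-ene-8-carboxylate (cis)
Product: 10 7-Ar-2,2,3,3-tetramethoxy-N-(quinolin-8-yl)bicyclo[2.2.2]oct-5-ene-8-carboxamide, configuration as 9
Conditions: 8-aminoquinoline (3 equiv), AlMe3 (3 equiv), toluene, 0 → 90 °C; aq. potassium sodium tartrate work-up
Reagents that add atoms: 8-aminoquinoline, Nc1cccc2cccnc12
Why: Weinreb amidation with the dimethylaluminium amide converts the hindered ester directly and without base, so the cis configuration at C8 needed for step 7 is kept.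

Step 7
Reactants: 10 the cis 8-aminoquinoline amide; 11 methyl acrylate (3 equiv)
Product: 12 methyl (E)-3-[7-Ar-2,2,3,3-tetramethoxy-8-(quinolin-8-ylcarbamoyl)bicyclo[2.2.2]oct-5-en-5-yl]prop-2-enoate, C7/C8 cis as in 10
Conditions: Pd(OAc)2 (10 mol %), 1,4-benzoquinone (20 mol %), MnO2 (3 equiv), PivOH (1 equiv), MeCN, 60 °C
Reagents that add atoms: none
Why: Fujiwara–Moritani oxidative olefination, in which the cis amide pointing at the C5=C6 bridge delivers divalent palladium to C5–H through a six-membered palladacycle (the known mode for γ,δ-unsaturated 8-aminoquinoline amides), and acrylate insertion with β-hydride elimination gives the (E)-dienoate without touching a stereocentre.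

Step 8
Reactants: 12 the olefinated cis amide
Product: 14 PMB 7-Ar-2,2,3,3-tetramethoxy-5-[(E)-3-(4-methoxybenzyloxy)-3-oxoprop-1-enyl]bicyclo[2.2.2]oct-5-ene-8-carboxylate, C8 ester now trans to the C7 aryl (ester syn to the ketal bridge, aryl syn to the diene bridge), via N-Boc imide 13 (not isolated)
Conditions: Boc2O (3 equiv), DMAP (0.5 equiv), MeCN, 50 °C; evaporate; then PMBOH (10 equiv), NaH (1.5 equiv), THF, 0 → 40 °C; H2O quench at 0 °C
Reagents that add atoms: 4-methoxybenzyl alcohol, COc1ccc(CO)cc1; di-tert-butyl dicarbonate, CC(C)(C)OC(=O)OC(=O)OC(C)(C)C (its Boc group is carried only by 13)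
Why: N-Boc activation twists the amide so that the benzylic alkoxide cleaves the acyl–N bond and also transesterifies the dienoate, and reversible enolisation of the new C8 ester under the same alkoxide should move it out of the eclipsing contact with the C7 aryl group into the thermodynamically preferred trans position.

Step 9
Reactants: 14 the trans bis-PMB diester
Product: 15 (E)-3-[7-Ar-2,2,3,3-tetramethoxy-8-(4-methoxybenzyloxycarbonyl)bicyclo[2.2.2]oct-5-en-5-yl]prop-2-enoic acid, trans as in 14
Conditions: LiOH·H2O (1.2 equiv), THF/H2O 3:1, 0 °C; dilute HCl to pH 4 at 0 °C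
Reagents that add atoms: lithium hydroxide, [Li+].[OH-]
Why: Saponification selective by hindrance, the exposed dienoate ester being hydrolysed while the C8 ester, flanked by C7–aryl, bridgehead C4 and the C3 methoxy groups, should survive.

Step 10
Reactants: 16 (R)-danshensu ((2R)-3-(3,4-dihydroxyphenyl)-2-hydroxypropanoic acid)
Product: 17 (5R)-5-[(2,2-dimethyl-1,3-benzodioxol-5-yl)methyl]-2,2-dimethyl-1,3-dioxolan-4-one
Conditions: 2,2-dimethoxypropane, TsOH·H2O (cat.), acetone/benzene, reflux through 4 Å MS
Reagents that add atoms: 2,2-dimethoxypropane, COC(C)(C)OC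
Why: Acid-catalysed transketalisation protects the catechol as its acetonide and ties the α-hydroxy acid into a dioxolanone, the stereocentre not being involved.

Step 11
Reactants: 17 the bis-acetonide
Product: 18 PMB (2R)-3-(2,2-dimethyl-1,3-benzodioxol-5-yl)-2-hydroxypropanoate
Conditions: PMBOH (3 equiv), K2CO3 (0.2 equiv), THF, rt
Reagents that add atoms: 4-methoxybenzyl alcohol, COc1ccc(CO)cc1
Why: The dioxolanone is an activated ester, so base-catalysed alcoholysis releases acetone and gives the α-hydroxy ester with the carbinol free, while the benzodioxole is inert to base and the mild carbonate does not enolise the lactate.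

Step 12
Reactants: 15 the dienoic acid; 18 the protected danshensu alcohol
Product: 19 fully protected yunnaneic acid C (dienoate ester of 15 with the hydroxyl of 18; two PMB esters, two acetonides, two dimethyl ketals)
Conditions: EDC·HCl, DMAP (cat.), CH2Cl2, 0 °C → rt
Reagents that add atoms: none
Why: Steglich esterification, whose carbodiimide/DMAP conditions are too weakly basic to disturb the lactate stereocentre or C8.

Step 13
Reactants: 19 fully protected yunnaneic acid C
Product: 20 yunnaneic acid C
Conditions: TFA/H2O 9:1, anisole (10 equiv), 0 °C → rt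
Reagents that add atoms: water, O
Why: Acidic global deprotection, in which aqueous TFA hydrolyses both dimethyl ketals (the α-keto ketal being the slow stage) and both acetonides and ionises the two PMB esters with anisole trapping the benzyl cations, while the dienoate–lactate ester and all stereocentres are stable to acid.

**Compound list**

1 | veratrole (1,2-dimethoxybenzene) | COc1ccccc1OC | starting material
2 | 5,5,6,6-tetramethoxycyclohexa-1,3-diene | COC1(OC)C=CC=CC1(OC)OC | intermediate
3 | (E)-1,2-bis(phenylsulfonyl)ethene | O=S(=O)(/C=C/S(=O)(=O)c1ccccc1)c1ccccc1 | starting material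
4 | racemic trans-2,2,3,3-tetramethoxy-7,8-bis(phenylsulfonyl)bicyclo[2.2.2]oct-5-ene (one enantiomer drawn) | C1=C[C@H]2C(OC)(OC)C(OC)(OC)[C@@H]1[C@@H](S(=O)(=O)c1ccccc1)[C@@H]2S(=O)(=O)c1ccccc1 | intermediate
5 | 2,2,3,3-tetramethoxybicyclo[2.2.2]octa-5,7-diene (achiral) | COC1(OC)C2C=CC(C=C2)C1(OC)OC | intermediate
6 | 2,2-dimethyl-1,3-benzodioxole | CC1(C)Oc2ccccc2O1 | starting material
7 | 5-iodo-2,2-dimethyl-1,3-benzodioxole | CC1(C)Oc2ccc(I)cc2O1 | intermediate
8 | carbon monoxide | [C-]#[O+] | starting material
9 | methyl 7-Ar-2,2,3,3-tetramethoxybicyclo[2.2.2]oct-5-ene-8-carboxylate, aryl and ester cis, both syn to C5=C6 | C1=C[C@H]2C(OC)(OC)C(OC)(OC)[C@@H]1[C@@H](C(=O)OC)[C@H]2c1ccc2OC(C)(C)Oc2c1 | intermediate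
10 | cis 8-aminoquinoline amide of the C8 acid | C1=C[C@H]2C(OC)(OC)C(OC)(OC)[C@@H]1[C@@H](C(=O)Nc1cccc3cccnc13)[C@H]2c1ccc2OC(C)(C)Oc2c1 | intermediate
11 | methyl acrylate | C=CC(=O)OC | starting material
12 | C5 (E)-methyl acrylate, cis 8-aminoquinoline amide | COC(=O)/C=C/C1=C[C@H]2C(OC)(OC)C(OC)(OC)[C@@H]1[C@@H](C(=O)Nc1cccc3cccnc13)[C@H]2c1ccc2OC(C)(C)Oc2c1 | intermediate
13 | N-Boc imide of 12 | COC(=O)/C=C/C1=C[C@H]2C(OC)(OC)C(OC)(OC)[C@@H]1[C@@H](C(=O)N(C(=O)OC(C)(C)C)c1cccc3cccnc13)[C@H]2c1ccc2OC(C)(C)Oc2c1 | intermediate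
14 | trans bis-PMB diester (C8 ester syn to the ketal bridge) | O=C(/C=C/C1=C[C@H]2C(OC)(OC)C(OC)(OC)[C@@H]1[C@H](C(=O)OCc1ccc(OC)cc1)[C@H]2c1ccc2OC(C)(C)Oc2c1)OCc1ccc(OC)cc1 | intermediate
15 | trans dienoic acid with C8 PMB ester | O=C(O)/C=C/C1=C[C@H]2C(OC)(OC)C(OC)(OC)[C@@H]1[C@H](C(=O)OCc1ccc(OC)cc1)[C@H]2c1ccc2OC(C)(C)Oc2c1 | intermediate
16 | (R)-danshensu | O[C@H](Cc1ccc(O)c(O)c1)C(=O)O | starting material
17 | (5R)-5-[(2,2-dimethyl-1,3-benzodioxol-5-yl)methyl]-2,2-dimethyl-1,3-dioxolan-4-one | O1[C@H](Cc2ccc3OC(C)(C)Oc3c2)C(=O)OC1(C)C | intermediate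
18 | PMB (2R)-3-(2,2-dimethyl-1,3-benzodioxol-5-yl)-2-hydroxypropanoate | O[C@H](Cc1ccc2OC(C)(C)Oc2c1)C(=O)OCc1ccc(OC)cc1 | intermediate
19 | fully protected yunnaneic acid C | O=C(/C=C/C1=C[C@H]2C(OC)(OC)C(OC)(OC)[C@@H]1[C@H](C(=O)OCc1ccc(OC)cc1)[C@H]2c1ccc2OC(C)(C)Oc2c1)O[C@H](Cc1ccc2OC(C)(C)Oc2c1)C(=O)OCc1ccc(OC)cc1 | intermediate
20 | yunnaneic acid C | O=C(/C=C/C1=C[C@H]2C(=O)C(=O)[C@@H]1[C@H](C(=O)O)[C@H]2c1ccc(O)c(O)c1)O[C@H](Cc1ccc(O)c(O)c1)C(=O)O | target

**Step count.** Total: 13 steps. Longest linear sequence: 10 steps (1, 2, 3, 5, 6, 7, 8, 9, 12, 13) from veratrole.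

**Steps most likely to fail**

1. Step 5 (Proposed new method). The process at risk is the choice between the enantiotopic alkene carbons, which may be weak. In addition, CO may insert into the aryl–palladium bond before the only mildly strained alkene does, which diverts the iodide to the methyl benzoate. The fallback uses known chemistry and sets out from 2 and 7. Sonogashira coupling of 7 with methyl propiolate (PdCl2(PPh3)2, CuI, K2CO3, THF) gives methyl 3-(2,2-dimethyl-1,3-benzodioxol-5-yl)prop-2-ynoate F1. Semi-hydrogenation (H2, Pd/CaCO3 poisoned with Pb(OAc)2, quinoline) gives methyl (Z)-3-(2,2-dimethyl-1,3-benzodioxol-5-yl)prop-2-enoate F2. Diels–Alder reaction of F2 with diene 2 (toluene, 110 °C, or high pressure at rt) should follow the endo rule and place aryl and ester cis and syn to the new alkene. This gives 9 as a racemate with the enantiomer of 9 F3, which is removed by preparative chromatography on a chiral phase. The route is rejoined at 9.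

2. Step 7. The process at risk is C5–H palladation, which may lose to palladation of the nearby aryl ortho position or to amide-directed nucleopalladation of the alkene, and the oxidant may erode material. The fallback uses no C–H activation and sets out from 9, with the cis carboxyl serving as an internal nucleophile. Me3SnOH (1,2-dichloroethane, 70 °C) gives the cis 7-Ar-2,2,3,3-tetramethoxybicyclo[2.2.2]oct-5-ene-8-carboxylic acid F4. I2/NaHCO3 (MeCN/H2O) closes the C5-O, C6-iodo γ-lactone F5. Bu3SnH/AIBN (benzene, 80 °C) removes iodine to give the C8-carbonyl-to-C5-oxygen lactone F6. LiOH (THF/H2O), then PMBCl/Cs2CO3 (DMF), gives the cis C5-hydroxy C8-PMB ester F7. Dess–Martin oxidation gives the C5 ketone F8, enolisable only toward C6. KN(SiMe3)2/PhNTf2 (THF, −78 °C) gives the C5 enol triflate F9. Heck coupling with methyl acrylate 11 (Pd(OAc)2, PPh3, K2CO3, DMF, 60 °C) gives the cis C8-PMB ester C5-(E)-methyl acrylate F10. NaH/PMBOH in THF, as in the second half of step 8, then inverts C8 and exchanges the methyl ester, and the route is rejoined at 14.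

3. Step 8. The process at risk is attack of the alkoxide at the carbamate carbonyl of the congested imide 13, which only returns 12, and incomplete inversion at C8. The fallback sets out from 12 and uses no N-activation. NaOH in EtOH/H2O at 110 °C (sealed vessel) should epimerise the free amide at C8 and then hydrolyse it together with the methyl ester. This gives the trans (E)-3-(8-carboxy-7-Ar-2,2,3,3-tetramethoxybicyclo[2.2.2]oct-5-en-5-yl)prop-2-enoic acid F11. PMBCl/Cs2CO3 (DMF) esterifies both carboxyl groups, and the route is rejoined at 14.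

**Further compounds**

F1 | step 5 | methyl 3-(2,2-dimethyl-1,3-benzodioxol-5-yl)prop-2-ynoate | COC(=O)C#Cc1ccc2OC(C)(C)Oc2c1
F2 | step 5 | methyl (Z)-3-(2,2-dimethyl-1,3-benzodioxol-5-yl)prop-2-enoate | COC(=O)/C=C\c1ccc2OC(C)(C)Oc2c1
F3 | step 5 | enantiomer of 9 | C1=C[C@@H]2C(OC)(OC)C(OC)(OC)[C@H]1[C@H](C(=O)OC)[C@@H]2c1ccc2OC(C)(C)Oc2c1
F4 | step 7 | cis 7-Ar-2,2,3,3-tetramethoxybicyclo[2.2.2]oct-5-ene-8-carboxylic acid | C1=C[C@H]2C(OC)(OC)C(OC)(OC)[C@@H]1[C@@H](C(=O)O)[C@H]2c1ccc2OC(C)(C)Oc2c1
F5 | step 7 | C5-O, C6-iodo γ-lactone (iodine syn to the ketal bridge) | O=C1O[C@@H]2[C@@H](I)[C@H]3C(OC)(OC)C(OC)(OC)[C@@H]2[C@@H]1[C@H]3c1ccc2OC(C)(C)Oc2c1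
F6 | step 7 | C8-carbonyl-to-C5-oxygen γ-lactone | O=C1O[C@@H]2C[C@H]3C(OC)(OC)C(OC)(OC)[C@@H]2[C@@H]1[C@H]3c1ccc2OC(C)(C)Oc2c1
F7 | step 7 | cis C5-hydroxy C8-PMB ester | O[C@@H]1C[C@H]2C(OC)(OC)C(OC)(OC)[C@@H]1[C@@H](C(=O)OCc1ccc(OC)cc1)[C@H]2c1ccc2OC(C)(C)Oc2c1
F8 | step 7 | cis C5-keto C8-PMB ester | O=C1C[C@H]2C(OC)(OC)C(OC)(OC)[C@@H]1[C@@H](C(=O)OCc1ccc(OC)cc1)[C@H]2c1ccc2OC(C)(C)Oc2c1
F9 | step 7 | C5 enol triflate, cis C8-PMB ester | O=S(=O)(OC1=C[C@H]2C(OC)(OC)C(OC)(OC)[C@@H]1[C@@H](C(=O)OCc1ccc(OC)cc1)[C@H]2c1ccc2OC(C)(C)Oc2c1)C(F)(F)F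
F10 | step 7 | cis C8-PMB ester C5-(E)-methyl acrylate | COC(=O)/C=C/C1=C[C@H]2C(OC)(OC)C(OC)(OC)[C@@H]1[C@@H](C(=O)OCc1ccc(OC)cc1)[C@H]2c1ccc2OC(C)(C)Oc2c1
F11 | step 8 | trans (E)-3-(8-carboxy-7-Ar-2,2,3,3-tetramethoxybicyclo[2.2.2]oct-5-en-5-yl)prop-2-enoic acid | O=C(O)/C=C/C1=C[C@H]2C(OC)(OC)C(OC)(OC)[C@@H]1[C@H](C(=O)O)[C@H]2c1ccc2OC(C)(C)Oc2c1
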